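**Retrosynthetic overview**
1. Target ⇐ C15–C16 epoxide closed last through a bromohydrin; C3 ketone by oxidation; C10 carbinol by MeMgBr addition to a C10 ketone.
2. C10 ketone ⇐ key C–O step: a silyl triflate-triggered epoxonium cascade on an acyclic bis-epoxide that forms the oxepane C2–O bond (ring A) and the C6–C11 bond (ring B) in one operation, with the complete right half already attached.
3. Cascade precursor ⇐ aldol condensation (C11–C12) of the Shi bis-epoxide of (E)-geranylacetone with a right-half aldehyde.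
4. Right-half aldehyde ⇐ Claisen rearrangement on a cyclohept-2-enol (sets C14, places C15=C16) ⇐ enone ⇐ radical two-carbon ring expansion of a cis-bicyclo[3.3.0]octan-3-one.
5. Bicyclooctanone ⇐ dichloroketene/diazomethane/cuprate cyclopentanone annulation on (R)-linalool-derived 1-methylcyclopent-2-enol. Ring order: D, then C (five-membered, expanded to seven), then A and B together, epoxide last.

Numbering used: squalene-type labels; C2 (CMe2–O), C3 (ketone), C6/C7 (A/B fusion), C10 (carbinol), C11, C12–C13 (linker), C14–C23 (ring C, C15–C16 epoxide, C23 gem-dimethyl), C18/C22 (C/D fusion), C19 (ring D carbinol).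

**Route**

Step 1
Reactants: 1 (R)-(−)-linalool
Product: 2 (R)-1-methylcyclopent-2-en-1-ol
Conditions: second-generation Grubbs catalyst RuCl2(H2IMes)(PCy3)(=CHPh) (0.5 mol%), CH2Cl2, 40 °C
Reagents that add atoms: none
Why: Ring-closing metathesis between the vinyl group and the trisubstituted alkene, accelerated by the free allylic hydroxyl, expels isobutene and leaves the (R)-carbinol centre (future C19) untouched.

Step 2
Reactants: 2 (R)-1-methylcyclopent-2-en-1-ol
Product: 3 (R)-triethyl[(1-methylcyclopent-2-en-1-yl)oxy]silane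
Conditions: Et3SiOTf, 2,6-lutidine, CH2Cl2, −78 → 0 °C
Reagents that add atoms: triethylsilyl triflate, CC[Si](CC)(CC)OS(=O)(=O)C(F)(F)F
Why: Silyl triflate silylation of the tertiary alcohol protects it and places a bulky group on one face of the ring alkene.

Step 3
Reactants: 3 (R)-triethyl[(1-methylcyclopent-2-en-1-yl)oxy]silane
Product: 4 cis-6,6-dichloro-2-methyl-2-(triethylsilyloxy)bicyclo[3.2.0]heptan-7-one (C=O carbon on the bridgehead next to the carbinol carbon; both bridgehead H cis to OSiEt3)
Conditions: Cl3CCOCl, Zn–Cu couple, POCl3, Et2O, rt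
Reagents that add atoms: trichloroacetyl chloride, ClC(=O)C(Cl)(Cl)Cl
Why: Ketene–alkene [2+2] cycloaddition, suprafacial on the face anti to OSiEt3, sets the cis fusion (future C18 and C22); the carbonyl carbon bonds to the alkene carbon next to the oxygenated quaternary centre, because positive charge develops better at the remote carbon, which also takes the bulkier CCl2 end.

Step 4
Reactants: 4 cis-6,6-dichloro-2-methyl-2-(triethylsilyloxy)bicyclo[3.2.0]heptan-7-one
Product: 5 cis-2,2-dichloro-6-methyl-6-(triethylsilyloxy)bicyclo[3.3.0]octan-3-one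
Conditions: CH2N2, Et2O, 0 °C; AcOH quench
Reagents that add atoms: diazomethane, C=[N+]=[N-]
Why: Diazomethane homologation of an α,α-dichlorocyclobutanone (Tiffeneau–Demjanov type), in which only the non-halogenated α-carbon migrates, with retention, inserts the future C17 between the carbonyl (C16) and C18.

Step 5
Reactants: 5 cis-2,2-dichloro-6-methyl-6-(triethylsilyloxy)bicyclo[3.3.0]octan-3-one
Product: 6 cis-2,2,6-trimethyl-6-(triethylsilyloxy)bicyclo[3.3.0]octan-3-one
Conditions: Me2CuLi (4 equiv), Et2O, −40 °C; then MeI, DMPU, −40 °C → rt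
Reagents that add atoms: lithium dimethylcuprate, [Li+].C[Cu-]C; iodomethane, CI
Why: Reductive alkylation of the α,α-dichloro ketone (chlorine–copper exchange, substitution to the α-methyl enolate, C-methylation) builds the gem-dimethyl carbon C23 regiospecifically.

Step 6
Reactants: 6 cis-2,2,6-trimethyl-6-(triethylsilyloxy)bicyclo[3.3.0]octan-3-one
Product: 7 cis-2,2,6-trimethyl-3-(prop-1-en-2-yl)-6-(triethylsilyloxy)bicyclo[3.3.0]octan-3-ol
Conditions: CH2=C(CH3)MgBr, CeCl3, THF, −78 → 0 °C
Reagents that add atoms: isopropenylmagnesium bromide, CC(=C)[Mg]Br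
Why: Organocerium 1,2-addition to the hindered, enolizable ketone from the convex face; the new carbinol configuration is erased in step 7.

Step 7
Reactants: 7 cis-2,2,6-trimethyl-3-(prop-1-en-2-yl)-6-(triethylsilyloxy)bicyclo[3.3.0]octan-3-ol
Product: 8 cis-fused 1,4,4,6-tetramethyl-1-(triethylsilyloxy)octahydroazulen-7(1H)-one (azulene numbering; H-3a and H-8a cis to each other and to OSiEt3; C6 epimers)
Conditions: [Ir(dF(CF3)ppy)2(5,5′-d(CF3)bpy)]PF6 (2 mol%), 2,4,6-collidine, 2,4,6-triisopropylbenzenethiol (10 mol%), CH2Cl2, blue LEDs, rt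
Reagents that add atoms: none
Why: Photocatalytic proton-coupled electron transfer gives the alkoxy radical, β-scission toward the tertiary C23 radical reveals a methacryloyl acceptor, and polarity-matched 7-endo Giese recyclization at its CH2 terminus (radical two-carbon ring expansion) forms ring C with the cis fusion untouched.

Step 8
Reactants: 8 cis-fused 1,4,4,6-tetramethyl-1-(triethylsilyloxy)octahydroazulen-7(1H)-one
Product: 10 cis-fused 1,4,4,6-tetramethyl-1-(triethylsilyloxy)-2,3,3a,4,8,8a-hexahydroazulen-7(1H)-one, via trimethylsilyl enol ether 9 (not isolated)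
Conditions: Me3SiCl, NaI, Et3N, MeCN, rt; then Pd(OAc)2 (10 mol%), O2, DMSO, 60 °C
Reagents that add atoms: none
Why: Saegusa–Ito dehydrogenation through the thermodynamic, more substituted silyl enol ether puts the double bond at C14=C15, endocyclic β-hydride elimination being preferred.

Step 9
Reactants: 10 cis-fused 1,4,4,6-tetramethyl-1-(triethylsilyloxy)-2,3,3a,4,8,8a-hexahydroazulen-7(1H)-one
Product: 11 (7S)-1,4,4,6-tetramethyl-1-(triethylsilyloxy)-1,2,3,3a,4,7,8,8a-octahydroazulen-7-ol (OH trans to H-3a and H-8a)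
Conditions: (R)-2-methyl-CBS-oxazaborolidine (20 mol%), BH3·SMe2, THF, −30 °C
Reagents that add atoms: none
Why: Corey–Bakshi–Shibata reduction with the α-methyl alkene arm as the large group delivers hydride from the convex face (the side of the ring-fusion hydrogens), reagent and substrate matched, giving the C16 (S)-carbinol.

Step 10
Reactants: 11 (7S)-1,4,4,6-tetramethyl-1-(triethylsilyloxy)-1,2,3,3a,4,7,8,8a-octahydroazulen-7-ol
Product: 13 2-[1,4,4,6-tetramethyl-1-(triethylsilyloxy)-1,2,3,3a,4,5,8,8a-octahydroazulen-5-yl]acetaldehyde (side chain at C5 trans to H-3a and H-8a; C6=C7 alkene), via allyl vinyl ether 12 (not isolated)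
Conditions: ethyl vinyl ether, Hg(OAc)2 (20 mol%), reflux; evaporate; then toluene, NaHCO3, 150 °C (sealed tube)
Reagents that add atoms: ethyl vinyl ether, C=COCC
Why: Vinyl ether exchange followed by thermal Claisen [3,3] rearrangement; suprafacial transfer places the CH2CHO group at C14 on the face the oxygen leaves, which sets C14 and moves the alkene to C15=C16.

Step 11
Reactants: 14 (E)-geranylacetone
Product: 15 (5R,6R,9R)-5,6:9,10-diepoxy-6,10-dimethylundecan-2-one
Conditions: D-fructose-derived Shi ketone (60 mol%), Oxone (2KHSO5·KHSO4·K2SO4), K2CO3, Bu4NHSO4, MeCN–CH2(OMe)2–aq. Na2B4O7 buffer (pH 10.5), 0 °C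
Reagents that add atoms: potassium peroxymonosulfate (active part of Oxone), [K+].[O-]S(=O)(=O)OO
Why: Shi asymmetric epoxidation of both trisubstituted alkenes through the spiro dioxirane transition state gives the (R)-configured epoxide carbons (future C3, C6, C7); the methyl ketone is inert.

Step 12
Reactants: 15 (5R,6R,9R)-5,6:9,10-diepoxy-6,10-dimethylundecan-2-one; 13 right-half aldehyde
Product: 18 (E)-enone joining both halves (C10 ketone, C11=C12 alkene, both epoxides and C19 OSiEt3 intact), via aldol adduct 16 (not isolated), via β-acetoxy ketone 17 (not isolated)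
Conditions: 15 (1.3 equiv), LiN(i-Pr)2, THF, −78 °C; 13; then Ac2O, −78 → 0 °C; DBU, 0 °C → rt
Reagents that add atoms: none
Why: Kinetic deprotonation at the methyl group, aldol addition to 13, in situ acetylation and E1cB elimination (aldol condensation) give the (E)-enone and form the C11–C12 bond.

Step 13
Reactants: 18 (E)-enone joining both halves
Product: 21 tetracyclic keto diol (rings A and B formed; C10 ketone; 3R OH; C19 OH; C15=C16 alkene), via triethylsilyl enol ether 19 (not isolated), via bis-silyl ether 20 (not isolated)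
Conditions: Et3SiH (1.05 equiv), RhCl(PPh3)3 (2 mol%), PhH, 50 °C; evaporate; then Me3SiOTf (1.2 equiv), 2,6-di-tert-butyl-4-methylpyridine, CH2Cl2 (0.01 M), −78 °C; then 1 M HCl, THF–MeOH, rt
Reagents that add atoms: none
Why: Proposed new method: a one-flask reductive epoxonium cascade in which Rh–H 1,4-hydrosilylation turns the enone regiospecifically into the (Z)-trisubstituted enol silane C10(OSiEt3)=C11, Me3SiOTf then silylates the terminal epoxide, the 6,7-epoxide oxygen attacks its tertiary C2 (7-endo C–O bond, bicyclic epoxonium ion), and the enol silane carbon C11 opens the epoxonium anti at tertiary C6 through a chair transition state, which gives the trans A/B fusion (C6 inverted, C7 retained) and the equatorial C11 side chain (also the thermodynamic epimer next to the ketone); the closest known reaction is the silyl triflate-promoted tandem oxa-/carbacyclization of 1,5-diepoxides terminated by 1,1-disubstituted methyl-ketone enol silanes, not yet shown for a trisubstituted enol silane made by conjugate hydrosilylation or beside a remote trisubstituted alkene.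

Step 14
Reactants: 21 tetracyclic keto diol
Product: 22 triol (C10 tertiary alcohol, 10S; 3R OH; C19 OH; C15=C16 alkene)
Conditions: MeMgBr (6 equiv), CeCl3, THF, −78 → 0 °C
Reagents that add atoms: methylmagnesium bromide, C[Mg]Br
Why: Nucleophilic addition to the cyclohexanone from the equatorial direction, because the axial C6 methyl blocks the axial path, gives the axial C10 hydroxyl and equatorial methyl; CeCl3 suppresses enolization.

Step 15
Reactants: 22 triol
Product: 23 C3 ketone diol (15,16-alkene)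
Conditions: Dess–Martin periodinane, NaHCO3, CH2Cl2, rt
Reagents that add atoms: none
Why: Dess–Martin oxidation of the only secondary alcohol; the two tertiary alcohols and the alkene are inert.

Step 16
Reactants: 23 C3 ketone diol (15,16-alkene)
Product: 25 CNP0259752.1, via bromohydrin 24 (not isolated)
Conditions: N-bromosuccinimide, acetone–H2O (4:1), 0 °C; then K2CO3, MeOH, rt
Reagents that add atoms: water, O
Why: Halohydrin route: bromonium formation on the more open face (the side of H14, H18 and H22, anti to the C14 side chain), anti attack of water and base-induced SN2 closure place the epoxide oxygen syn to the C14 side chain (C15 R, C16 S), the contrasteric outcome familiar from steroidal 5β,6β-epoxides.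

**Compound list**
1 | (R)-(−)-linalool | C=C[C@](C)(O)CCC=C(C)C | starting material
2 | (R)-1-methylcyclopent-2-en-1-ol | C[C@]1(O)C=CCC1 | intermediate
3 | (R)-triethyl[(1-methylcyclopent-2-en-1-yl)oxy]silane | CC[Si](CC)(CC)O[C@@]1(C)C=CCC1 | intermediate
4 | cis-6,6-dichloro-2-methyl-2-(triethylsilyloxy)bicyclo[3.2.0]heptan-7-one, bridgehead H cis to OSiEt3 | CC[Si](CC)(CC)O[C@]1(C)CC[C@@H]2[C@H]1C(=O)C2(Cl)Cl | intermediate
5 | cis-2,2-dichloro-6-methyl-6-(triethylsilyloxy)bicyclo[3.3.0]octan-3-one | CC[Si](CC)(CC)O[C@]1(C)CC[C@@H]2[C@H]1CC(=O)C2(Cl)Cl | intermediate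
6 | cis-2,2,6-trimethyl-6-(triethylsilyloxy)bicyclo[3.3.0]octan-3-one | CC[Si](CC)(CC)O[C@]1(C)CC[C@@H]2[C@H]1CC(=O)C2(C)C | intermediate
7 | cis-2,2,6-trimethyl-3-(prop-1-en-2-yl)-6-(triethylsilyloxy)bicyclo[3.3.0]octan-3-ol, isopropenyl on the convex face | CC[Si](CC)(CC)O[C@]1(C)CC[C@@H]2[C@H]1C[C@@](O)(C(C)=C)C2(C)C | intermediate
8 | cis-fused 1,4,4,6-tetramethyl-1-(triethylsilyloxy)octahydroazulen-7(1H)-one, C6 epimers | CC[Si](CC)(CC)O[C@]1(C)CC[C@@H]2[C@H]1CC(=O)C(C)CC2(C)C | intermediate
9 | 7-trimethylsilyloxy 6,7-enol ether of 8 | CC[Si](CC)(CC)O[C@]1(C)CC[C@@H]2[C@H]1CC(O[Si](C)(C)C)=C(C)CC2(C)C | intermediate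
10 | cis-fused 1,4,4,6-tetramethyl-1-(triethylsilyloxy)-2,3,3a,4,8,8a-hexahydroazulen-7(1H)-one | CC[Si](CC)(CC)O[C@]1(C)CC[C@@H]2[C@H]1CC(=O)C(C)=CC2(C)C | intermediate
11 | (7S)-allylic alcohol of 10, OH trans to the ring-fusion H atoms | CC[Si](CC)(CC)O[C@]1(C)CC[C@@H]2[C@H]1C[C@H](O)C(C)=CC2(C)C | intermediate
12 | vinyl ether of 11 | CC[Si](CC)(CC)O[C@]1(C)CC[C@@H]2[C@H]1C[C@H](OC=C)C(C)=CC2(C)C | intermediate
13 | right-half aldehyde, CH2CHO at C14 trans to the ring-fusion H atoms, C15=C16 alkene | CC[Si](CC)(CC)O[C@]1(C)CC[C@@H]2[C@H]1CC=C(C)[C@H](CC=O)C2(C)C | intermediate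
14 | (E)-geranylacetone, (5E)-6,10-dimethylundeca-5,9-dien-2-one | CC(C)=CCC/C(C)=C/CCC(C)=O | starting material
15 | (5R,6R,9R)-5,6:9,10-diepoxy-6,10-dimethylundecan-2-one | CC(=O)CC[C@H]1O[C@]1(C)CC[C@H]1OC1(C)C | intermediate
16 | aldol adduct of 15 and 13, C12 carbinol epimers | CC[Si](CC)(CC)O[C@]1(C)CC[C@@H]2[C@H]1CC=C(C)[C@H](CC(O)CC(=O)CC[C@H]3O[C@]3(C)CC[C@H]3OC3(C)C)C2(C)C | intermediate
17 | acetate of 16 | CC[Si](CC)(CC)O[C@]1(C)CC[C@@H]2[C@H]1CC=C(C)[C@H](CC(OC(C)=O)CC(=O)CC[C@H]3O[C@]3(C)CC[C@H]3OC3(C)C)C2(C)C | intermediate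
18 | (E)-enone, C10 ketone, C11=C12 | CC[Si](CC)(CC)O[C@]1(C)CC[C@@H]2[C@H]1CC=C(C)[C@H](C/C=C/C(=O)CC[C@H]3O[C@]3(C)CC[C@H]3OC3(C)C)C2(C)C | intermediate
19 | (Z)-triethylsilyl enol ether, C10(OSiEt3)=C11 | CC[Si](CC)(CC)O[C@]1(C)CC[C@@H]2[C@H]1CC=C(C)[C@H](CC/C=C(\O[Si](CC)(CC)CC)CC[C@H]3O[C@]3(C)CC[C@H]3OC3(C)C)C2(C)C | intermediate
20 | tetracyclic C10 ketone, C3 OSiMe3, C19 OSiEt3 | CC1(C)O[C@@H]2CCC(=O)[C@H](CC[C@@H]3C(C)(C)[C@@H]4CC[C@@](C)(O[Si](CC)(CC)CC)[C@@H]4CC=C3C)[C@@]2(C)CC[C@H]1O[Si](C)(C)C | intermediate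
21 | tetracyclic keto diol, C10 ketone, 3R OH, C19 OH | CC1(C)O[C@@H]2CCC(=O)[C@H](CC[C@@H]3C(C)(C)[C@@H]4CC[C@@](C)(O)[C@@H]4CC=C3C)[C@@]2(C)CC[C@H]1O | intermediate
22 | triol, 10S tertiary alcohol | CC1(C)O[C@@H]2CC[C@](C)(O)[C@H](CC[C@@H]3C(C)(C)[C@@H]4CC[C@@](C)(O)[C@@H]4CC=C3C)[C@@]2(C)CC[C@H]1O | intermediate
23 | C3 ketone diol, 15,16-alkene | CC1(C)O[C@@H]2CC[C@](C)(O)[C@H](CC[C@@H]3C(C)(C)[C@@H]4CC[C@@](C)(O)[C@@H]4CC=C3C)[C@@]2(C)CCC1=O | intermediate
24 | bromohydrin, C15 OH syn to the C14 side chain, C16 Br anti | CC1(C)O[C@@H]2CC[C@](C)(O)[C@H](CC[C@@H]3C(C)(C)[C@@H]4CC[C@@](C)(O)[C@@H]4C[C@@H](Br)[C@]3(C)O)[C@@]2(C)CCC1=O | intermediate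
25 | CNP0259752.1 | CC1(C)O[C@@H]2CC[C@](C)(O)[C@H](CC[C@@H]3C(C)(C)[C@@H]4CC[C@@](C)(O)[C@@H]4C[C@@H]4O[C@@]43C)[C@@]2(C)CCC1=O | target

**Totals and risks**
Total step count: 16. Longest linear sequence: 15 (steps 1–10, then 12–16).

Most likely to fail:

Step 13 (the proposed new cascade, run late on the full skeleton). The fallback uses known chemistry only; it sets out from 15 and comes back at 20. Compound 15 is converted (LiN(i-Pr)2, t-BuMe2SiCl, THF–DMPU, −78 °C) into its terminal tert-butyldimethylsilyl enol ether F1. The precedented cascade for this enol silane type (Me3SiOTf, 2,6-di-tert-butyl-4-methylpyridine, CH2Cl2, −78 °C) gives the bicyclic rings A/B ketone F2. Saegusa–Ito oxidation (LiN(i-Pr)2, Me3SiCl; then Pd(OAc)2, MeCN) can only give the C8=C9 enone F3, because C6 is quaternary. Deprotonation of F3 at C11 (LiN(i-Pr)2, −78 °C), aldol addition to 13, acetylation and DBU elimination give the cross-conjugated dienone F4. Conjugate reduction of both enone double bonds with [(Ph3P)CuH]6 (wet benzene), then K2CO3/MeOH equilibration at C11, gives 20, which is desilylated to 21 as in step 13.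

Step 7 (7-endo recyclization must outrun reduction of the tertiary radical). The fallback sets out from 6 and comes back at 8. Baeyer–Villiger oxidation of 6 (m-CPBA, NaHCO3; the quaternary carbon migrates) gives the δ-lactone F5. Opening with MeNH(OMe)·HCl/i-PrMgCl gives the hydroxy Weinreb amide F6, and isopropenylmagnesium bromide gives the hydroxy enone F7. Acylation with methyl chlorooxoacetate and hydrolysis with CsOH give the cesium oxalate F8. Visible-light decarboxylation ([Ir(dF(CF3)ppy)2(dtbbpy)]PF6, DME–DMF–H2O, blue LEDs) generates the same tertiary C23 radical, which closes 7-endo onto the enone to give 8.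

Step 16 (facial course of bromonium formation and opening on ring C; a peracid would be expected to give the other epoxide, so it is not the backup). The fallback sets out from 23 and comes back at 25: direct, catalyst-controlled Shi epoxidation with the L-fructose-derived ketone (the enantiomer of the step 11 catalyst), Oxone, K2CO3, buffered MeCN–CH2(OMe)2, 0 °C. By the spiro transition-state model this enantiomer delivers oxygen to the face syn to the C14 side chain. This is the mismatched pairing with the substrate bias, so it is a weaker backup. No new compound is involved.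

**Further compounds**
F1 | step 13 | terminal tert-butyldimethylsilyl enol ether of 15 | C=C(O[Si](C)(C)C(C)(C)C)CC[C@H]1O[C@]1(C)CC[C@H]1OC1(C)C
F2 | step 13 | rings A/B ketone, trans-fused oxepane–cyclohexanone, C3 OSiMe3, C11 unsubstituted | CC1(C)O[C@@H]2CCC(=O)C[C@@]2(C)CC[C@H]1O[Si](C)(C)C
F3 | step 13 | C8=C9 enone of F2 | CC1(C)O[C@@H]2C=CC(=O)C[C@@]2(C)CC[C@H]1O[Si](C)(C)C
F4 | step 13 | cross-conjugated dienone, C11=C12 alkylidene (geometry not controlled), C3 OSiMe3, C19 OSiEt3 | CC1(C)O[C@@H]2C=CC(=O)C(=CC[C@@H]3C(C)(C)[C@@H]4CC[C@@](C)(O[Si](CC)(CC)CC)[C@@H]4CC=C3C)[C@@]2(C)CC[C@H]1O[Si](C)(C)C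
F5 | step 7 | cis-fused δ-lactone from Baeyer–Villiger oxidation of 6 | CC[Si](CC)(CC)O[C@]1(C)CC[C@@H]2[C@H]1CC(=O)OC2(C)C
F6 | step 7 | hydroxy Weinreb amide | CC[Si](CC)(CC)O[C@]1(C)CC[C@@H](C(C)(C)O)[C@H]1CC(=O)N(C)OC
F7 | step 7 | hydroxy isopropenyl ketone | CC[Si](CC)(CC)O[C@]1(C)CC[C@@H](C(C)(C)O)[C@H]1CC(=O)C(C)=C
F8 | step 7 | cesium oxalate of F7 | CC[Si](CC)(CC)O[C@]1(C)CC[C@@H](C(C)(C)OC(=O)C(=O)[O-])[C@H]1CC(=O)C(C)=C.[Cs+]
F0 | step 16 | none | none
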